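The data are calculated with constants of no real substance, noise included.

Start from the leftover: take the coupling partner charged, subtract the starting material, and express the difference as a fraction of the starting material charge. Call that the spare partner. Sunday's spare is 0.200, and its mono adduct stands at 75% at 6.00 min and 74% at 30.0 min. Thursday's spare is 2.55, and its mono adduct falls from 71% at 4.00 min to 8% at 30.0 min. Two runs establish no rate law, and spare partner falls as a run goes on, so what follows is a rough working assumption of my own: the loss of mono adduct goes with the spare partner charged, and a flask can be read on Thursday's curve with its clock rescaled. For elm that rescaling is the clock ratio, elm's spare over Thursday's, 0.784.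

| flask | starting material | coupling partner | capture agent | remark | time |
|---|---|---|---|---|---|
| Sunday's | 0.020 M | 0.024 M | 1 mM | run made earlier |  |
| Thursday's | 0.020 M | 0.071 M | 1 mM | run made earlier |  |
| maple | 0.020 M | 0.0500 M | 1.00 mM |  | 30 min |
| alder | 0.020 M | 0.0160 M | 1.00 mM |  | 30 min |
| elm | 0.020 M | 0.0600 M | 1.00 mM |  | 30 min |

| run | time / min | mono adduct / % | triple product / % |
|---|---|---|---|
| Sunday's | 2.50 | 65 | 0 |
| Sunday's | 4.00 | 70 | 1 |
| Sunday's | 6.00 | 75 | 1 |
| Sunday's | 8.00 | 74 | 4 |
| Sunday's | 12.0 | 75 | 0 |
| Sunday's | 20.0 | 74 | 2 |
| Sunday's | 30.0 | 74 | 3 |
| Thursday's | 4.00 | 71 | 16 |
| Thursday's | 8.00 | 49 | 28 |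
| Thursday's | 12.0 | 34 | 33 |
| Thursday's | 15.0 | 27 | 36 |
| Thursday's | 20.0 | 19 | 40 |
| Thursday's | 25.0 | 15 | 39 |
| Thursday's | 30.0 | 8 | 42 |

(each reading ± 1.5 percentage points)

- which of these holds the largest part of the starting material at the end of maple (starting material / double product / mono adduct / triple product)
- which of these holds the largest part of the starting material at the end of alder (starting material / double product / mono adduct / triple product)
- which of these holds the largest part of the starting material at the end of elm (starting material / double product / mono adduct / triple product)
- amount of mono adduct at the end of elm, in percent of the starting material charged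



Your choice is the partner charge. Alder holds less partner than starting material, so partner is its limiting reagent, its spare is −0.200, and you should expect a Sunday-like stall with mono adduct on top. On that assumption elm's 30 min corresponds to 23.5 min on Thursday's curve, where the readings interpolate to 16.2% mono adduct. Maple's 30 min corresponds in the same way to 17.6 min, giving an estimate of 22.8%, which is more mono adduct than the estimate for elm. Thursday's readings at 25.0 min leave 46.0% unaccounted for, which I take as double product, more than the 39% triple product. To bring mono adduct down, charge elm's partner and leave the rest.

The forecast names double product for maple, mono adduct for alder and double product for elm. It gives elm 17% mono adduct, between 12% and 22%, a little above my 16.2%, and says “Sunday stalls because partner runs out”.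

Elm ends with 18.0% mono adduct, 46.6% double product and 31.2% triple product; maple ends on double product and alder on mono adduct.

    starting material + coupling partner → mono adduct (k = 0.500 M⁻¹ s⁻¹)
    coupling partner + mono adduct → double product (k = 0.0380 M⁻¹ s⁻¹)
    coupling partner + double product ⇌ triple product (K = 37.0 M⁻¹, k = 0.830 M⁻¹ s⁻¹)
    mono adduct + capture agent → trapped intermediate (k = 0.120 M⁻¹ s⁻¹)

In elm at 30.0 min, the exchange between double and triple product relaxes with a half-life of 0.255 min, far shorter than the 27.5 min of the flask's slowest mode. Double and triple product thus adjust to each other within moments, while the flask as a whole still moves on the long time. The clock ratio puts elm's 8.0 min at 6.27 min on Thursday's curve, where the readings interpolate to 58.5%, and elm read at that time holds 55.3% mono adduct.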